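**Retrosynthetic overview**

- The target is epicatechin-(4β→6)-epicatechin-(4β→6)-epicatechin (units T, M, B; every unit 2R,3R, both interflavan bonds 3,4-trans). The last step is hydrogenolysis of its tetradeca-O-benzyl ether.
- The strategy rests on unit B: its C4 is a CH2 bonded to C4a of ring A, and C6 of that ring (para to O1, between O5 and O7) carries C4 of unit M. Direct alkylation of an epicatechin ring A goes to C8 instead, so ring C of unit B is closed last, by C4–C4a bond formation from a terminal epoxide onto a ring whose two carbons ortho to O1 are equivalent.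
- The epoxy ether comes from a Mitsunobu etherification (O1–C2, inversion) of a 2,6-bis(benzyloxy)-4-hydroxyphenyl group on C4 of unit M with an epoxy alcohol from a Sharpless kinetic resolution. That aryl group comes from Friedel–Crafts capture of the C4 cation of unit M by phloroglucinol, followed by differentiation of the para oxygen.
- Unit M is built the same way on unit T: C4 cation of benzylated (−)-epicatechin plus phloroglucinol, etherification, 6-endo epoxide–arene closure, then benzylic oxidation at C4 of unit M.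
- Ring order: the rings of unit T come from (−)-epicatechin; ring A of M (phloroglucinol), then ring C of M; ring A of B (phloroglucinol), then ring C of B; the catechol ring of M and of B comes with the epoxy alcohol.

Key step: step 19

Remark: 3,4-bis(benzyloxy)benzaldehyde, the dibenzyl ether of 3,4-dihydroxybenzaldehyde, is taken as a commercial compound, so no catechol benzylation is counted.

**Route**

Step 1
Reactants: 1 (−)-epicatechin
Product: 2 5,7,3′,4′-tetra-O-benzyl-(−)-epicatechin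
Conditions: BnBr (4.4 equiv), K2CO3, DMF, 0 °C → rt
Reagents that add atoms: benzyl bromide, BrCc1ccccc1
Why: Williamson etherification; K2CO3 deprotonates only the four phenols, so the secondary 3-OH stays free and C2 and C3 are not touched.

Step 2
Reactants: 2 5,7,3′,4′-tetra-O-benzyl-(−)-epicatechin
Product: 3 3,5,7,3′,4′-penta-O-benzyl-(−)-epicatechin
Conditions: NaH, BnBr, Bu4NI (cat.), DMF, 0 °C → rt
Reagents that add atoms: benzyl bromide, BrCc1ccccc1
Why: Williamson etherification of the sodium alkoxide caps the 3-OH before C4 is oxidised; no stereocentre is affected.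

Step 3
Reactants: 3 3,5,7,3′,4′-penta-O-benzyl-(−)-epicatechin
Product: 4 3,5,7,3′,4′-penta-O-benzyl-4β-(2-ethoxyethoxy)-(−)-epicatechin (3,4-trans)
Conditions: DDQ, HOCH2CH2OEt, CH2Cl2, rt
Reagents that add atoms: 2-ethoxyethanol, CCOCCO
Why: Oxidative benzylic C–H functionalisation: DDQ abstracts hydride from C4, which is conjugated with the trioxygenated ring A, and the alcohol adds to the cation on the β face, away from the 3-OBn and 2-aryl groups, so the new C4 centre should be 3,4-trans.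

Step 4
Reactants: 4 3,5,7,3′,4′-penta-O-benzyl-4β-(2-ethoxyethoxy)-(−)-epicatechin; 5 phloroglucinol
Product: 6 3,5,7,3′,4′-penta-O-benzyl-4β-(2,4,6-trihydroxyphenyl)-(−)-epicatechin
Conditions: 5 (6 equiv), BF3·OEt2, THF/CH2Cl2 (1:4), −20 → 0 °C
Reagents that add atoms: none
Why: Friedel–Crafts alkylation: the Lewis acid ionises the C4 ether, and phloroglucinol (three equivalent ring carbons, used in excess against double alkylation) attacks the cation anti to the 3-OBn group, which sets 4β (3,4-trans).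

Step 5
Reactants: 6 3,5,7,3′,4′-penta-O-benzyl-4β-(2,4,6-trihydroxyphenyl)-(−)-epicatechin
Product: 7 3,5,7,3′,4′-penta-O-benzyl-4β-[2,6-dihydroxy-4-(triisopropylsilyloxy)phenyl]-(−)-epicatechin
Conditions: TIPSCl (1.05 equiv), imidazole, DMF, 0 °C
Reagents that add atoms: triisopropylsilyl chloride, CC(C)[Si](Cl)(C(C)C)C(C)C
Why: Sterically controlled silylation: the two hydroxyls next to the flavanyl group are shielded, so the bulky silyl chloride should take the unhindered para hydroxyl, the future O1 of unit M.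

Step 6
Reactants: 7 3,5,7,3′,4′-penta-O-benzyl-4β-[2,6-dihydroxy-4-(triisopropylsilyloxy)phenyl]-(−)-epicatechin
Product: 8 3,5,7,3′,4′-penta-O-benzyl-4β-[2,6-bis(benzyloxy)-4-(triisopropylsilyloxy)phenyl]-(−)-epicatechin
Conditions: BnBr, K2CO3, Bu4NI (cat.), acetone, 50 °C
Reagents that add atoms: benzyl bromide, BrCc1ccccc1
Why: Williamson etherification of the two remaining phenols under carbonate conditions that an aryl triisopropylsilyl ether tolerates.

Step 7
Reactants: 8 3,5,7,3′,4′-penta-O-benzyl-4β-[2,6-bis(benzyloxy)-4-(triisopropylsilyloxy)phenyl]-(−)-epicatechin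
Product: 9 3,5,7,3′,4′-penta-O-benzyl-4β-[2,6-bis(benzyloxy)-4-hydroxyphenyl]-(−)-epicatechin
Conditions: TBAF, AcOH, THF, 0 °C
Reagents that add atoms: none
Why: Fluoride cleavage of the aryl silyl ether, buffered with acetic acid, leaves the benzyl ethers and the C4–aryl bond untouched.

Step 8
Reactants: 10 3,4-bis(benzyloxy)benzaldehyde
Product: 11 rac-1-[3,4-bis(benzyloxy)phenyl]prop-2-en-1-ol
Conditions: CH2=CHMgBr, THF, −78 → 0 °C; H2O work-up
Reagents that add atoms: vinylmagnesium bromide, C=C[Mg]Br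
Why: Grignard 1,2-addition to the aldehyde; the carbinol centre is formed racemic and is resolved in the next step.

Step 9
Reactants: 11 rac-1-[3,4-bis(benzyloxy)phenyl]prop-2-en-1-ol
Product: 12 (S)-[3,4-bis(benzyloxy)phenyl][(2R)-oxiran-2-yl]methanol (erythro)
Conditions: Ti(OiPr)4 (0.2 equiv), L-(+)-DIPT (0.25 equiv), t-BuOOH (0.6 equiv), 4 Å MS, CH2Cl2, −20 °C
Reagents that add atoms: tert-butyl hydroperoxide, CC(C)(C)OO
Why: Sharpless kinetic resolution: with L-(+)-diisopropyl tartrate the (R)-enantiomer of 11 is expected to be epoxidised much faster and to give the erythro (anti) epoxy alcohol, so reagent control sets the oxirane centre (R) and selects the carbinol centre (S; the descriptor changes only because the oxirane outranks the aryl group), and unreacted (S)-11 is removed by chromatography.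

Step 10
Reactants: 9 3,5,7,3′,4′-penta-O-benzyl-4β-[2,6-bis(benzyloxy)-4-hydroxyphenyl]-(−)-epicatechin; 12 (S)-[3,4-bis(benzyloxy)phenyl][(2R)-oxiran-2-yl]methanol
Product: 13 3,5,7,3′,4′-penta-O-benzyl-4β-{2,6-bis(benzyloxy)-4-[(R)-[3,4-bis(benzyloxy)phenyl][(2R)-oxiran-2-yl]methoxy]phenyl}-(−)-epicatechin
Conditions: PPh3, DIAD, toluene, 0 °C → rt
Reagents that add atoms: none
Why: Mitsunobu etherification: the phenoxide of 9 displaces the oxyphosphonium of 12 with inversion at the benzylic carbon (S → R, the future C2 of unit M), the oxirane being inert to these neutral conditions and the non-polar solvent holding back ionisation.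

Step 11
Reactants: 13 3,5,7,3′,4′-penta-O-benzyl-4β-{2,6-bis(benzyloxy)-4-[(R)-[3,4-bis(benzyloxy)phenyl][(2R)-oxiran-2-yl]methoxy]phenyl}-(−)-epicatechin
Product: 14 nona-O-benzyl epicatechin-(4β→6)-epicatechin with free 3-OH in unit M (M: 2R,3R)
Conditions: AuCl3 (5 mol %), AgOTf (15 mol %), ClCH2CH2Cl, 0 °C → rt
Reagents that add atoms: none
Why: Epoxide–arene cycloalkylation (intramolecular Friedel–Crafts): the gold Lewis acid activates the oxirane and the ring carbon ortho to the ether oxygen attacks the CH2 in a 6-endo closure that forms C4–C4a of unit M and frees its 3-OH; C2 and C3 are carried over unchanged (2,3-cis), and the two ortho carbons are equivalent, so only the 4→6 linkage can result.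

Step 12
Reactants: 14 nona-O-benzyl epicatechin-(4β→6)-epicatechin with free 3-OH in unit M
Product: 15 deca-O-benzyl epicatechin-(4β→6)-epicatechin (perbenzylated procyanidin B5)
Conditions: NaH, BnBr, Bu4NI (cat.), DMF, 0 °C → rt
Reagents that add atoms: benzyl bromide, BrCc1ccccc1
Why: Williamson etherification of the 3-OH of unit M, so that the coming oxidation and the later Mitsunobu step meet no free alcohol.

Step 13
Reactants: 15 deca-O-benzyl epicatechin-(4β→6)-epicatechin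
Product: 16 deca-O-benzyl epicatechin-(4β→6)-epicatechin carrying a 4β-(2-ethoxyethoxy) group at C4 of unit M
Conditions: DDQ, HOCH2CH2OEt, CH2Cl2, rt
Reagents that add atoms: 2-ethoxyethanol, CCOCCO
Why: The same DDQ benzylic oxidation as in step 3, now at the only ring CH2 of the dimer (C4 of M); the tertiary C4–H of unit T is flanked by two aryl groups and poorly aligned with the π system of its ring A, and the alcohol should again enter trans to the 3-OBn group (4β).

Step 14
Reactants: 16 deca-O-benzyl dimer with 4β-(2-ethoxyethoxy) at C4 of unit M; 5 phloroglucinol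
Product: 17 deca-O-benzyl epicatechin-(4β→6)-epicatechin carrying a 4β-(2,4,6-trihydroxyphenyl) group at C4 of unit M
Conditions: 5 (6 equiv), BF3·OEt2, THF/CH2Cl2 (1:4), −20 → 0 °C
Reagents that add atoms: none
Why: Friedel–Crafts alkylation as in step 4: the crowded cation at C4 of M is captured by the small, symmetric and very nucleophilic phloroglucinol on the β face, anti to the 3-OBn group, which sets 4β of unit M and forms the C4(M)–C6(B) bond.

Step 15
Reactants: 17 deca-O-benzyl dimer with 4β-(2,4,6-trihydroxyphenyl) at C4 of unit M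
Product: 18 deca-O-benzyl dimer with 4β-[2,6-dihydroxy-4-(triisopropylsilyloxy)phenyl] at C4 of unit M
Conditions: TIPSCl (1.05 equiv), imidazole, DMF, 0 °C
Reagents that add atoms: triisopropylsilyl chloride, CC(C)[Si](Cl)(C(C)C)C(C)C
Why: Sterically controlled silylation of the unhindered para hydroxyl, the future O1 of unit B, as in step 5.

Step 16
Reactants: 18 deca-O-benzyl dimer with 4β-[2,6-dihydroxy-4-(triisopropylsilyloxy)phenyl] at C4 of unit M
Product: 19 deca-O-benzyl dimer with 4β-[2,6-bis(benzyloxy)-4-(triisopropylsilyloxy)phenyl] at C4 of unit M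
Conditions: BnBr, K2CO3, Bu4NI (cat.), acetone, 50 °C
Reagents that add atoms: benzyl bromide, BrCc1ccccc1
Why: Williamson etherification of the two hindered phenols, as in step 6.

Step 17
Reactants: 19 deca-O-benzyl dimer with 4β-[2,6-bis(benzyloxy)-4-(triisopropylsilyloxy)phenyl] at C4 of unit M
Product: 20 deca-O-benzyl dimer with 4β-[2,6-bis(benzyloxy)-4-hydroxyphenyl] at C4 of unit M
Conditions: TBAF, AcOH, THF, 0 °C
Reagents that add atoms: none
Why: Buffered fluoride cleavage of the aryl silyl ether, as in step 7.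

Step 18
Reactants: 20 deca-O-benzyl dimer with 4β-[2,6-bis(benzyloxy)-4-hydroxyphenyl] at C4 of unit M; 12 (S)-[3,4-bis(benzyloxy)phenyl][(2R)-oxiran-2-yl]methanol
Product: 21 deca-O-benzyl dimer with 4β-{2,6-bis(benzyloxy)-4-[(R)-[3,4-bis(benzyloxy)phenyl][(2R)-oxiran-2-yl]methoxy]phenyl} at C4 of unit M
Conditions: PPh3, DIAD, toluene, 0 °C → rt
Reagents that add atoms: none
Why: Mitsunobu etherification with inversion at the benzylic carbon (S → R, the future C2 of unit B), as in step 10; the phenol oxygen is unhindered because it sits para to the bulky substituent.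

Step 19
Reactants: 21 deca-O-benzyl dimer with 4β-{2,6-bis(benzyloxy)-4-[(R)-[3,4-bis(benzyloxy)phenyl][(2R)-oxiran-2-yl]methoxy]phenyl} at C4 of unit M
Product: 22 tetradeca-O-benzyl epicatechin-(4β→6)-epicatechin-(4β→6)-epicatechin with free 3-OH in unit B
Conditions: AuCl3 (5 mol %), AgOTf (15 mol %), ClCH2CH2Cl, 0 °C → rt
Reagents that add atoms: none
Why: AuCl3 and AgOTf give a cationic trivalent gold Lewis acid that binds the oxirane oxygen of 21; the trioxygenated benzene ring then attacks the terminal CH2 through a carbon ortho to the ether oxygen in an SN2-like Friedel–Crafts alkylation, and rearomatisation with proton transfer to the alkoxide frees the C3 hydroxyl. The closest known reaction type is the gold- or Lewis-acid-catalysed cycloalkylation of aryl glycidyl ethers and of 1-aryl-2,3-epoxypropyl aryl ethers to chroman-3-ols and flavan-3-ols. The one ring formed, ring C of unit B, closes in 6-endo-tet mode by the C4–C4a bond, the oxirane being the only ring opened. No stereocentre is created: C2 (R, from the Mitsunobu inversion) and C3 (R, from the Sharpless resolution) take no part in the bond-forming event and should deliver the 2,3-cis relation unchanged. The step needs 6-endo attack at CH2 over 5-exo attack at C3 and over ionisation of the benzylic C2–O bond; the C2 oxygen disfavours positive charge at C3, the primary carbon is open to backside attack, the ring with three oxygen donors is nucleophilic enough to react near room temperature under a mild catalytic activator, and the oxirane withdraws electron density from C2. Arene regiochemistry needs no control, because the ether oxygen (the future O1) is para to the carbon that carries C4 of unit M, so both ortho carbons are equivalent and either closure gives the 4→6 linkage.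

Step 20
Reactants: 22 tetradeca-O-benzyl epicatechin-(4β→6)-epicatechin-(4β→6)-epicatechin with free 3-OH in unit B
Product: 23 epicatechin-(4β→6)-epicatechin-(4β→6)-epicatechin (target)
Conditions: H2 (1 atm), Pd(OH)2/C, THF/MeOH/H2O, rt, under argon on work-up
Reagents that add atoms: none
Why: Catalytic hydrogenolysis cleaves all fourteen O-benzyl groups and is the standard way to release oligomeric flavan-3-ols without touching the interflavan C–C bonds, the pyran rings or any stereocentre.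

**Compound list**

1 | (−)-epicatechin | Oc1cc(O)c2c(c1)O[C@H](c1ccc(O)c(O)c1)[C@H](O)C2 | starting material
2 | 5,7,3′,4′-tetra-O-benzyl-(−)-epicatechin | C(c9ccccc9)Oc1cc(OCc9ccccc9)c2c(c1)O[C@H](c8ccc(OCc9ccccc9)c(OCc9ccccc9)c8)[C@H](O)C2 | intermediate
3 | 3,5,7,3′,4′-penta-O-benzyl-(−)-epicatechin | C(c9ccccc9)Oc1cc(OCc9ccccc9)c2c(c1)O[C@H](c8ccc(OCc9ccccc9)c(OCc9ccccc9)c8)[C@H](OCc9ccccc9)C2 | intermediate
4 | 3,5,7,3′,4′-penta-O-benzyl-4β-(2-ethoxyethoxy)-(−)-epicatechin | C(c9ccccc9)Oc1cc(OCc9ccccc9)c2c(c1)O[C@H](c8ccc(OCc9ccccc9)c(OCc9ccccc9)c8)[C@H](OCc9ccccc9)[C@H]2OCCOCC | intermediate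
5 | phloroglucinol | Oc1cc(O)cc(O)c1 | starting material
6 | 3,5,7,3′,4′-penta-O-benzyl-4β-(2,4,6-trihydroxyphenyl)-(−)-epicatechin | C(c9ccccc9)Oc1cc(OCc9ccccc9)c2c(c1)O[C@H](c8ccc(OCc9ccccc9)c(OCc9ccccc9)c8)[C@H](OCc9ccccc9)[C@H]2c1c(O)cc(O)cc1O | intermediate
7 | 3,5,7,3′,4′-penta-O-benzyl-4β-[2,6-dihydroxy-4-(triisopropylsilyloxy)phenyl]-(−)-epicatechin | C(c9ccccc9)Oc1cc(OCc9ccccc9)c2c(c1)O[C@H](c8ccc(OCc9ccccc9)c(OCc9ccccc9)c8)[C@H](OCc9ccccc9)[C@H]2c1c(O)cc(O[Si](C(C)C)(C(C)C)C(C)C)cc1O | intermediate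
8 | 3,5,7,3′,4′-penta-O-benzyl-4β-[2,6-bis(benzyloxy)-4-(triisopropylsilyloxy)phenyl]-(−)-epicatechin | C(c9ccccc9)Oc1cc(OCc9ccccc9)c2c(c1)O[C@H](c8ccc(OCc9ccccc9)c(OCc9ccccc9)c8)[C@H](OCc9ccccc9)[C@H]2c1c(OCc9ccccc9)cc(O[Si](C(C)C)(C(C)C)C(C)C)cc1OCc9ccccc9 | intermediate
9 | 3,5,7,3′,4′-penta-O-benzyl-4β-[2,6-bis(benzyloxy)-4-hydroxyphenyl]-(−)-epicatechin | C(c9ccccc9)Oc1cc(OCc9ccccc9)c2c(c1)O[C@H](c8ccc(OCc9ccccc9)c(OCc9ccccc9)c8)[C@H](OCc9ccccc9)[C@H]2c1c(OCc9ccccc9)cc(O)cc1OCc9ccccc9 | intermediate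
10 | 3,4-bis(benzyloxy)benzaldehyde | O=Cc1ccc(OCc2ccccc2)c(OCc2ccccc2)c1 | starting material
11 | rac-1-[3,4-bis(benzyloxy)phenyl]prop-2-en-1-ol | C=CC(O)c1ccc(OCc2ccccc2)c(OCc2ccccc2)c1 | intermediate
12 | (S)-[3,4-bis(benzyloxy)phenyl][(2R)-oxiran-2-yl]methanol | O[C@@H](c1ccc(OCc2ccccc2)c(OCc2ccccc2)c1)[C@H]1CO1 | intermediate
13 | 3,5,7,3′,4′-penta-O-benzyl-4β-{2,6-bis(benzyloxy)-4-[(R)-[3,4-bis(benzyloxy)phenyl][(2R)-oxiran-2-yl]methoxy]phenyl}-(−)-epicatechin | C(c9ccccc9)Oc1cc(OCc9ccccc9)c2c(c1)O[C@H](c8ccc(OCc9ccccc9)c(OCc9ccccc9)c8)[C@H](OCc9ccccc9)[C@H]2c1c(OCc9ccccc9)cc(O[C@H](c8ccc(OCc9ccccc9)c(OCc9ccccc9)c8)[C@H]3CO3)cc1OCc9ccccc9 | intermediate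
14 | nona-O-benzyl epicatechin-(4β→6)-epicatechin, free 3-OH in unit M | C(c9ccccc9)Oc1cc(OCc9ccccc9)c2c(c1)O[C@H](c8ccc(OCc9ccccc9)c(OCc9ccccc9)c8)[C@H](OCc9ccccc9)[C@H]2c1c(OCc9ccccc9)cc2c(c1OCc9ccccc9)C[C@@H](O)[C@@H](c8ccc(OCc9ccccc9)c(OCc9ccccc9)c8)O2 | intermediate
15 | deca-O-benzyl epicatechin-(4β→6)-epicatechin | C(c9ccccc9)Oc1cc(OCc9ccccc9)c2c(c1)O[C@H](c8ccc(OCc9ccccc9)c(OCc9ccccc9)c8)[C@H](OCc9ccccc9)[C@H]2c1c(OCc9ccccc9)cc2c(c1OCc9ccccc9)C[C@@H](OCc9ccccc9)[C@@H](c8ccc(OCc9ccccc9)c(OCc9ccccc9)c8)O2 | intermediate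
16 | deca-O-benzyl dimer with 4β-(2-ethoxyethoxy) at C4 of unit M | C(c9ccccc9)Oc1cc(OCc9ccccc9)c2c(c1)O[C@H](c8ccc(OCc9ccccc9)c(OCc9ccccc9)c8)[C@H](OCc9ccccc9)[C@H]2c1c(OCc9ccccc9)cc2c(c1OCc9ccccc9)[C@H](OCCOCC)[C@@H](OCc9ccccc9)[C@@H](c8ccc(OCc9ccccc9)c(OCc9ccccc9)c8)O2 | intermediate
17 | deca-O-benzyl dimer with 4β-(2,4,6-trihydroxyphenyl) at C4 of unit M | C(c9ccccc9)Oc1cc(OCc9ccccc9)c2c(c1)O[C@H](c8ccc(OCc9ccccc9)c(OCc9ccccc9)c8)[C@H](OCc9ccccc9)[C@H]2c1c(OCc9ccccc9)cc2c(c1OCc9ccccc9)[C@H](c1c(O)cc(O)cc1O)[C@@H](OCc9ccccc9)[C@@H](c8ccc(OCc9ccccc9)c(OCc9ccccc9)c8)O2 | intermediate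
18 | deca-O-benzyl dimer with 4β-[2,6-dihydroxy-4-(triisopropylsilyloxy)phenyl] at C4 of unit M | C(c9ccccc9)Oc1cc(OCc9ccccc9)c2c(c1)O[C@H](c8ccc(OCc9ccccc9)c(OCc9ccccc9)c8)[C@H](OCc9ccccc9)[C@H]2c1c(OCc9ccccc9)cc2c(c1OCc9ccccc9)[C@H](c1c(O)cc(O[Si](C(C)C)(C(C)C)C(C)C)cc1O)[C@@H](OCc9ccccc9)[C@@H](c8ccc(OCc9ccccc9)c(OCc9ccccc9)c8)O2 | intermediate
19 | deca-O-benzyl dimer with 4β-[2,6-bis(benzyloxy)-4-(triisopropylsilyloxy)phenyl] at C4 of unit M | C(c9ccccc9)Oc1cc(OCc9ccccc9)c2c(c1)O[C@H](c8ccc(OCc9ccccc9)c(OCc9ccccc9)c8)[C@H](OCc9ccccc9)[C@H]2c1c(OCc9ccccc9)cc2c(c1OCc9ccccc9)[C@H](c1c(OCc9ccccc9)cc(O[Si](C(C)C)(C(C)C)C(C)C)cc1OCc9ccccc9)[C@@H](OCc9ccccc9)[C@@H](c8ccc(OCc9ccccc9)c(OCc9ccccc9)c8)O2 | intermediate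
20 | deca-O-benzyl dimer with 4β-[2,6-bis(benzyloxy)-4-hydroxyphenyl] at C4 of unit M | C(c9ccccc9)Oc1cc(OCc9ccccc9)c2c(c1)O[C@H](c8ccc(OCc9ccccc9)c(OCc9ccccc9)c8)[C@H](OCc9ccccc9)[C@H]2c1c(OCc9ccccc9)cc2c(c1OCc9ccccc9)[C@H](c1c(OCc9ccccc9)cc(O)cc1OCc9ccccc9)[C@@H](OCc9ccccc9)[C@@H](c8ccc(OCc9ccccc9)c(OCc9ccccc9)c8)O2 | intermediate
21 | deca-O-benzyl dimer with 4β-{2,6-bis(benzyloxy)-4-[(R)-[3,4-bis(benzyloxy)phenyl][(2R)-oxiran-2-yl]methoxy]phenyl} at C4 of unit M (key-step precursor) | C(c9ccccc9)Oc1cc(OCc9ccccc9)c2c(c1)O[C@H](c8ccc(OCc9ccccc9)c(OCc9ccccc9)c8)[C@H](OCc9ccccc9)[C@H]2c1c(OCc9ccccc9)cc2c(c1OCc9ccccc9)[C@H](c1c(OCc9ccccc9)cc(O[C@H](c8ccc(OCc9ccccc9)c(OCc9ccccc9)c8)[C@H]3CO3)cc1OCc9ccccc9)[C@@H](OCc9ccccc9)[C@@H](c8ccc(OCc9ccccc9)c(OCc9ccccc9)c8)O2 | intermediate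
22 | tetradeca-O-benzyl epicatechin-(4β→6)-epicatechin-(4β→6)-epicatechin, free 3-OH in unit B (key-step product) | C(c9ccccc9)Oc1cc(OCc9ccccc9)c2c(c1)O[C@H](c8ccc(OCc9ccccc9)c(OCc9ccccc9)c8)[C@H](OCc9ccccc9)[C@H]2c1c(OCc9ccccc9)cc2c(c1OCc9ccccc9)[C@H](c1c(OCc9ccccc9)cc3c(c1OCc9ccccc9)C[C@@H](O)[C@@H](c8ccc(OCc9ccccc9)c(OCc9ccccc9)c8)O3)[C@@H](OCc9ccccc9)[C@@H](c8ccc(OCc9ccccc9)c(OCc9ccccc9)c8)O2 | intermediate
23 | epicatechin-(4β→6)-epicatechin-(4β→6)-epicatechin (CNP0163146.2) | Oc1cc(O)c2c(c1)O[C@H](c1ccc(O)c(O)c1)[C@H](O)[C@H]2c1c(O)cc2c(c1O)[C@H](c1c(O)cc3c(c1O)C[C@@H](O)[C@@H](c1ccc(O)c(O)c1)O3)[C@@H](O)[C@@H](c1ccc(O)c(O)c1)O2 | target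

**Step count and risks**

Total step count: 20. Longest linear sequence: 18 steps (steps 1–7 and 10–20, from 1); steps 8 and 9 give the epoxy alcohol 12, which enters at steps 10 and 18.

Steps most likely to fail:

1. Step 19 (key ring closure). The activated oxirane may open at C3 in a 5-exo sense, or the benzylic C2–O bond may ionise, which would expel the phenol or scramble C2 instead of giving the 6-endo closure. The fallback sets out from 16 and 3 and comes back at 23. It makes the C4(M)–C6(B) bond by the known halogen-capping tactic, in which a C8 bromine steers a flavan nucleophile to C6. Compound 3 is brominated at C8 with NBS (CH2Cl2, −40 °C) to give 8-bromo-3,5,7,3′,4′-penta-O-benzylepicatechin F1. Compound 16 is capped with NBS at its three free ring A carbons (C6 and C8 of unit T, C8 of unit M) to give the tribromo dimer electrophile F2, which can no longer alkylate itself. TMSOTf in CH2Cl2 at −78 °C ionises F2 in the presence of excess F1, which can react only at C6 and on the β face of the cation, to give the tetrabromo pentadeca-O-benzyl trimer F3. Hydrogenolysis over Pd(OH)2/C with Et3N then removes the four bromines and all fifteen benzyl groups and gives 23.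

2. Step 13 (DDQ oxidation of the dimer). Hydride may be abstracted at the doubly benzylic C4–H of unit T, or C4 of unit M may be oxidised beyond the ether stage. The fallback sets out from 15 and comes back at 17. Pb(OAc)4 in benzene is a different oxidant class that acetoxylates flavan C4 methylene groups; it should convert 15 into the 4β-acetoxy deca-O-benzyl dimer F4 (acetate trans to the 3-OBn group of unit M). BF3·OEt2 with excess phloroglucinol then displaces the acetate through the same C4 cation and gives 17.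

3. Step 11 (first ring closure, on 13). The same competing oxirane openings and benzylic ionisation may occur when ring C of unit M is closed. The fallback sets out from 4 and 3 and comes back at 15. Compound 4 is capped at C6 and C8 with NBS to give 6,8-dibromo-3,5,7,3′,4′-penta-O-benzyl-4β-(2-ethoxyethoxy)epicatechin F5. TMSOTf-mediated Friedel–Crafts coupling of F5 with 8-bromo-penta-O-benzylepicatechin F1 (from 3 as above), which can react only at C6, gives the tribromo deca-O-benzyl epicatechin-(4β→6)-epicatechin F6. Bromine–lithium exchange with n-BuLi in THF at −78 °C followed by a methanol quench removes the three bromines and gives 15, from which the route continues at step 13.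

Further compounds
F1 | step 19 | 8-bromo-3,5,7,3′,4′-penta-O-benzyl-(−)-epicatechin | C(c9ccccc9)Oc1cc(OCc9ccccc9)c2c(c1Br)O[C@H](c8ccc(OCc9ccccc9)c(OCc9ccccc9)c8)[C@H](OCc9ccccc9)C2
F2 | step 19 | tribromo (C6 and C8 of unit T, C8 of unit M) deca-O-benzyl dimer with 4β-(2-ethoxyethoxy) at C4 of unit M | C(c9ccccc9)Oc1c(Br)c(OCc9ccccc9)c2c(c1Br)O[C@H](c8ccc(OCc9ccccc9)c(OCc9ccccc9)c8)[C@H](OCc9ccccc9)[C@H]2c1c(OCc9ccccc9)c(Br)c2c(c1OCc9ccccc9)[C@H](OCCOCC)[C@@H](OCc9ccccc9)[C@@H](c8ccc(OCc9ccccc9)c(OCc9ccccc9)c8)O2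
F3 | step 19 | tetrabromo pentadeca-O-benzyl epicatechin-(4β→6)-epicatechin-(4β→6)-epicatechin | C(c9ccccc9)Oc1c(Br)c(OCc9ccccc9)c2c(c1Br)O[C@H](c8ccc(OCc9ccccc9)c(OCc9ccccc9)c8)[C@H](OCc9ccccc9)[C@H]2c1c(OCc9ccccc9)c(Br)c2c(c1OCc9ccccc9)[C@H](c1c(OCc9ccccc9)c(Br)c3c(c1OCc9ccccc9)C[C@@H](OCc9ccccc9)[C@@H](c8ccc(OCc9ccccc9)c(OCc9ccccc9)c8)O3)[C@@H](OCc9ccccc9)[C@@H](c8ccc(OCc9ccccc9)c(OCc9ccccc9)c8)O2
F4 | step 13 | deca-O-benzyl dimer with 4β-acetoxy at C4 of unit M | C(c9ccccc9)Oc1cc(OCc9ccccc9)c2c(c1)O[C@H](c8ccc(OCc9ccccc9)c(OCc9ccccc9)c8)[C@H](OCc9ccccc9)[C@H]2c1c(OCc9ccccc9)cc2c(c1OCc9ccccc9)[C@H](OC(C)=O)[C@@H](OCc9ccccc9)[C@@H](c8ccc(OCc9ccccc9)c(OCc9ccccc9)c8)O2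
F5 | step 11 | 6,8-dibromo-3,5,7,3′,4′-penta-O-benzyl-4β-(2-ethoxyethoxy)-(−)-epicatechin | C(c9ccccc9)Oc1c(Br)c(OCc9ccccc9)c2c(c1Br)O[C@H](c8ccc(OCc9ccccc9)c(OCc9ccccc9)c8)[C@H](OCc9ccccc9)[C@H]2OCCOCC
F6 | step 11 | tribromo (C6 and C8 of unit T, C8 of unit M) deca-O-benzyl epicatechin-(4β→6)-epicatechin | C(c9ccccc9)Oc1c(Br)c(OCc9ccccc9)c2c(c1Br)O[C@H](c8ccc(OCc9ccccc9)c(OCc9ccccc9)c8)[C@H](OCc9ccccc9)[C@H]2c1c(OCc9ccccc9)c(Br)c2c(c1OCc9ccccc9)C[C@@H](OCc9ccccc9)[C@@H](c8ccc(OCc9ccccc9)c(OCc9ccccc9)c8)O2
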